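**Retrosynthetic overview** (quinic acid numbering, C7 = carboxyl carbon)
1. Target ⇐ hydrogenolysis of all benzyl groups ⇐ triple acylation of benzyl quinate with three equivalents of tri-O-benzylgalloyl chloride ⇐ benzyl alcoholysis of 1,5-quinide, whose lactone is a temporary second ring.
2. Quinide ⇐ OsO4 dihydroxylation of the C3=C4 ene-lactone on its convex face ⇐ lactonisation of the cis-5-hydroxy ester ⇐ hydroxyl-directed reduction of the C5 enone ⇐ dehydrogenation of the cyclohexanone.
3. Key disconnection: C6–C1 and C3–C4 of the carbocycle (formed first), by a proline-catalysed Michael/aldol [3+3] annulation of acetone (C4–C5–C6) with ethyl 2-oxobut-3-enoate (C7, C1–C3).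
4. Enabling feature: C5 lies between C4 and C6, so as a ketone it is the carbonyl of an acetone unit with two nucleophilic α-carbons. C1, the tertiary carbinol carbon bearing the carboxyl, is an α-keto ester carbonyl that is β-hydroxy-related to C5 through C6 and 1,5-related through C2–C3–C4, which makes C3 the β-carbon of a vinyl keto ester.
5. Stereochemistry: C1 is set by the catalyst in the key step, C5 is relayed from C1, and C3/C4 are relayed by the lactone bridge that the cis C1-carboxyl/C5-oxygen pair allows.

Key step: step 2

Remark: the sense of induction in step 2 is assigned with the Houk–List model of proline aldol catalysis (mirror image of the Hajos–Parrish case); if the opposite sense were found, L-proline would be used.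

**Step 1**
Reactants: 1 diethyl oxalate; 2 vinylmagnesium bromide
Product: 3 ethyl 2-oxobut-3-enoate
Conditions: 2 (1.0 equiv), 1 (1.5 equiv), THF/Et2O, −78 °C; 1 M HCl, −78 → 0 °C; used at once as a cold solution
Reagents that add atoms: none
Why: Acylation of a Grignard reagent with a dialkyl oxalate, the standard entry to α-keto esters, should stop after one addition at −78 °C with excess oxalate, and no stereocentre is formed.

**Step 2**
Reactants: 3 ethyl 2-oxobut-3-enoate; 4 acetone
Product: 6 ethyl (1S)-1-hydroxy-3-oxocyclohexane-1-carboxylate, via ethyl 2,6-dioxoheptanoate 5 (not isolated)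
Conditions: D-proline (30 mol %), acetone/DMSO (1:4), 3 added over 8 h, 4 °C → rt
Reagents that add atoms: none
Why: Proposed new method: the D-proline enamine of acetone should add to the unhindered CH2 terminus of enone 3 (C3–C4), and the C5=C6 enamine of the resulting diketo ester 5 should then attack the α-keto ester carbonyl (C6–C1); the closest known reaction types are the amine-catalysed [3+3] Michael/aldol annulation of ketones with β,γ-unsaturated α-keto esters and the Hajos–Parrish–Eder–Sauer–Wiechert cyclisation. The carbocycle closes in the 6-(enolendo)-exo-trig mode. The only new stereocentre, C1, is set in the aldol step by the catalyst: in the Houk–List transition state the anti-enamine attacks the ketone that is hydrogen-bonded to the proline carboxylic acid, the tether carbon C2 is forced gauche and the ester anti to the enamine carbon, which for D-proline should give the 1S carbinol. The step needs conjugate addition to win over 1,2-aldol addition and over polymerisation of 3, which the unsubstituted β-terminus, the reversibility of the tertiary aldol and slow addition of 3 into excess acetone should secure. Regiochemistry of the closure is not in question, because only attack of C6 on C1 gives a ring larger than four members.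

**Step 3**
Reactants: 6 ethyl (1S)-1-hydroxy-3-oxocyclohexane-1-carboxylate
Product: 7 ethyl (1S)-1-hydroxy-5-oxocyclohex-3-ene-1-carboxylate
Conditions: IBX (1.5 equiv), 4-methoxypyridine N-oxide (1.5 equiv), DMSO, 25 °C
Reagents that add atoms: none
Why: IBX-mediated α,β-dehydrogenation of a ketone can only give the C3=C4 enone, because C1 on the other side of the carbonyl carries no hydrogen, and the room-temperature variant should spare the tertiary β-hydroxyl and leave C1 untouched.

**Step 4**
Reactants: 7 ethyl (1S)-1-hydroxy-5-oxocyclohex-3-ene-1-carboxylate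
Product: 8 ethyl (1S,5R)-1,5-dihydroxycyclohex-3-ene-1-carboxylate
Conditions: Me4NBH(OAc)3 (5 equiv), MeCN/AcOH (1:1), −40 → −20 °C
Reagents that add atoms: none
Why: In this hydroxyl-directed 1,2-reduction (Evans–Saksena) the C1 hydroxyl binds boron and hydride is delivered to the carbonyl face on its own side, so the new C5 hydroxyl should end up trans to the C1 hydroxyl and cis to the ester (5R).

**Step 5**
Reactants: 8 ethyl (1S,5R)-1,5-dihydroxycyclohex-3-ene-1-carboxylate
Product: 9 (1S,5R)-1-hydroxy-6-oxabicyclo[3.2.1]oct-3-en-7-one
Conditions: DBU (20 mol %), toluene, 90 °C, EtOH distilled off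
Reagents that add atoms: none
Why: Intramolecular transesterification (lactonisation, 5-exo-trig) is possible because the C5 hydroxyl and the ester are cis-1,3, and it also proofreads step 4 since the C5 epimer cannot close.

**Step 6**
Reactants: 9 (1S,5R)-1-hydroxy-6-oxabicyclo[3.2.1]oct-3-en-7-one
Product: 10 1,5-quinide, (1S,3R,4R,5R)-1,3,4-trihydroxy-6-oxabicyclo[3.2.1]octan-7-one
Conditions: OsO4 (2 mol %), NMO (1.5 equiv), acetone/H2O (4:1), rt
Reagents that add atoms: OsO4 (O=[Os](=O)(=O)=O), N-methylmorpholine N-oxide (C[N+]1([O-])CCOCC1), water (O)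
Why: Catalytic syn-dihydroxylation (Upjohn) should occur on the convex face opposite the lactone bridge, which sets the C3 and C4 hydroxyls cis to each other and trans to the C5 oxygen, as in the classical conversion of this ene-lactone type into quinide.

**Step 7**
Reactants: 10 1,5-quinide; 11 benzyl alcohol
Product: 12 benzyl (1S,3R,4S,5R)-1,3,4,5-tetrahydroxycyclohexane-1-carboxylate (benzyl quinate)
Conditions: 11 (neat, 20 equiv), NaH (10 mol %), 0 °C → rt; AcOH
Reagents that add atoms: none
Why: Base-catalysed alcoholysis (transesterification) of the bridged γ-lactone by benzyl alkoxide, driven by the large excess of benzyl alcohol, should give the ring-opened benzyl ester without touching any stereocentre.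

**Step 8**
Reactants: 13 3,4,5-tris(benzyloxy)benzoic acid
Product: 14 3,4,5-tris(benzyloxy)benzoyl chloride
Conditions: (COCl)2 (1.5 equiv), DMF (cat.), CH2Cl2, 0 °C → rt
Reagents that add atoms: oxalyl chloride (ClC(=O)C(Cl)=O)
Why: Acid chloride formation with oxalyl chloride and catalytic DMF (Vilsmeier-type activation) is standard and leaves the benzyl ethers intact.

**Step 9**
Reactants: 12 benzyl quinate; 14 3,4,5-tris(benzyloxy)benzoyl chloride (three equivalents are incorporated, one per secondary hydroxyl)
Product: 15 benzyl 3,4,5-tris-O-[3,4,5-tris(benzyloxy)benzoyl]quinate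
Conditions: 14 (3.6 equiv in all), pyridine, DMAP (30 mol %), CH2Cl2, 0 °C → rt
Reagents that add atoms: tri-O-benzylgalloyl chloride as second and third equivalent of 14 (O=C(Cl)c1cc(OCc2ccccc2)c(OCc2ccccc2)c(OCc2ccccc2)c1.O=C(Cl)c1cc(OCc2ccccc2)c(OCc2ccccc2)c(OCc2ccccc2)c1)
Why: DMAP-catalysed acylation (nucleophilic catalysis) with three equivalents of 14 should esterify the three secondary hydroxyls at C3, C4 and C5 and leave the hindered tertiary C1 hydroxyl free at this stoichiometry, with retention at all three carbons because no ring C–O bond is broken.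

**Step 10**
Reactants: 15 benzyl 3,4,5-tris-O-[3,4,5-tris(benzyloxy)benzoyl]quinate
Product: 16 3,4,5-tri-O-galloylquinic acid (target)
Conditions: H2 (1 atm), Pd/C (10 %), THF/MeOH (1:1), rt
Reagents that add atoms: none
Why: Hydrogenolysis over Pd/C should remove the nine benzyl ethers and the benzyl ester under neutral conditions that leave the aryl esters and all stereocentres intact.

**Compound list**
1 | diethyl oxalate | CCOC(=O)C(=O)OCC | starting material
2 | vinylmagnesium bromide | C=C[Mg]Br | starting material
3 | ethyl 2-oxobut-3-enoate | C=CC(=O)C(=O)OCC | intermediate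
4 | acetone | CC(C)=O | starting material
5 | ethyl 2,6-dioxoheptanoate | CC(=O)CCCC(=O)C(=O)OCC | intermediate
6 | ethyl (1S)-1-hydroxy-3-oxocyclohexane-1-carboxylate | O=C1C[C@](O)(C(=O)OCC)CCC1 | intermediate
7 | ethyl (1S)-1-hydroxy-5-oxocyclohex-3-ene-1-carboxylate | O=C1C[C@](O)(C(=O)OCC)CC=C1 | intermediate
8 | ethyl (1S,5R)-1,5-dihydroxycyclohex-3-ene-1-carboxylate | O[C@@H]1C[C@](O)(C(=O)OCC)CC=C1 | intermediate
9 | (1S,5R)-1-hydroxy-6-oxabicyclo[3.2.1]oct-3-en-7-one | O=C1O[C@@H]2C[C@@]1(O)CC=C2 | intermediate
10 | 1,5-quinide, (1S,3R,4R,5R)-1,3,4-trihydroxy-6-oxabicyclo[3.2.1]octan-7-one | O=C1O[C@@H]2C[C@@]1(O)C[C@@H](O)[C@H]2O | intermediate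
11 | benzyl alcohol | OCc1ccccc1 | starting material
12 | benzyl (1S,3R,4S,5R)-1,3,4,5-tetrahydroxycyclohexane-1-carboxylate (benzyl quinate) | O[C@@H]1C[C@](O)(C(=O)OCc2ccccc2)C[C@@H](O)[C@H]1O | intermediate
13 | 3,4,5-tris(benzyloxy)benzoic acid | OC(=O)c1cc(OCc2ccccc2)c(OCc2ccccc2)c(OCc2ccccc2)c1 | starting material
14 | 3,4,5-tris(benzyloxy)benzoyl chloride | O=C(Cl)c1cc(OCc2ccccc2)c(OCc2ccccc2)c(OCc2ccccc2)c1 | intermediate
15 | benzyl 3,4,5-tris-O-[3,4,5-tris(benzyloxy)benzoyl]quinate | O=C(O[C@@H]1C[C@](O)(C(=O)OCc2ccccc2)C[C@@H](OC(=O)c2cc(OCc3ccccc3)c(OCc3ccccc3)c(OCc3ccccc3)c2)[C@H]1OC(=O)c1cc(OCc2ccccc2)c(OCc2ccccc2)c(OCc2ccccc2)c1)c1cc(OCc2ccccc2)c(OCc2ccccc2)c(OCc2ccccc2)c1 | intermediate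
16 | 3,4,5-tri-O-galloylquinic acid, (1S,3R,4S,5R)-1-hydroxy-3,4,5-tris[(3,4,5-trihydroxybenzoyl)oxy]cyclohexane-1-carboxylic acid | O=C(O[C@@H]1C[C@](O)(C(=O)O)C[C@@H](OC(=O)c2cc(O)c(O)c(O)c2)[C@H]1OC(=O)c1cc(O)c(O)c(O)c1)c1cc(O)c(O)c(O)c1 | target

**Step count and risks**
Total steps: 10. Longest linear sequence: 9 (steps 1–7, 9, 10); step 8 is a one-step side branch.

Step 2 (Proposed new method). Enone 3 may polymerise or add to itself faster than it is trapped, 1,2-aldol addition may compete, or the ring-closing aldol may show poor facial selectivity. Incomplete enantiopurity might be corrected by recrystallising lactone 9 or quinide 10. The fallback uses known chemistry, sets out from 1 and returns at 7, bypassing steps 2 and 3 and forming the two ring bonds in separate steps. Allylmagnesium bromide (THF, −78 °C) should give ethyl 2-oxopent-4-enoate F1. A Mukaiyama aldol addition of 2-(trimethylsilyloxy)buta-1,3-diene through its CH2 terminus, catalysed by Cu(OTf)2 with the (S,S)-t-Bu-box ligand (THF, −78 °C, acidic work-up), should give ethyl (2S)-2-hydroxy-4-oxo-2-(prop-2-en-1-yl)hex-5-enoate F2 by the si-face attack known for pyruvate-type keto esters. Ring-closing metathesis with the second-generation Hoveyda–Grubbs catalyst (CH2Cl2, 40 °C) should then give 7.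

Step 3. Dehydration of the tertiary β-hydroxy ketone or stalled conversion under the oxidising conditions may erode the material. The fallback sets out from 6 and returns at 7 by a Saegusa–Ito sequence. TMSOTf/Et3N (CH2Cl2, 0 °C) should give ethyl (1S)-1,3-bis(trimethylsilyloxy)cyclohex-3-ene-1-carboxylate F3, the enol ether forming on the less hindered C4 side. Pd(OAc)2 (MeCN, rt) should give ethyl (1S)-5-oxo-1-(trimethylsilyloxy)cyclohex-3-ene-1-carboxylate F4, and 1 M HCl in THF should release 7.

Step 1. A second Grignard addition or polymerisation of the enone during acylation and work-up may lower the supply of 3. The fallback sets out from 2 and returns at 3. Addition of 2 to ethyl glyoxylate (THF, −78 °C) should give racemic ethyl 2-hydroxybut-3-enoate F5, whose stereocentre is destroyed on oxidation with Dess–Martin periodinane (CH2Cl2, 0 °C) to a solution of 3 that is used directly.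

**Further compounds**
F1 | step 2 | ethyl 2-oxopent-4-enoate | C=CCC(=O)C(=O)OCC
F2 | step 2 | ethyl (2S)-2-hydroxy-4-oxo-2-(prop-2-en-1-yl)hex-5-enoate | C=CC(=O)C[C@](O)(C(=O)OCC)CC=C
F3 | step 3 | ethyl (1S)-1,3-bis(trimethylsilyloxy)cyclohex-3-ene-1-carboxylate | C[Si](C)(C)OC1=CCC[C@@](O[Si](C)(C)C)(C(=O)OCC)C1
F4 | step 3 | ethyl (1S)-5-oxo-1-(trimethylsilyloxy)cyclohex-3-ene-1-carboxylate | O=C1C[C@](O[Si](C)(C)C)(C(=O)OCC)CC=C1
F5 | step 1 | ethyl 2-hydroxybut-3-enoate (racemic) | C=CC(O)C(=O)OCC
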